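**Plan**

- Retrosynthesis: ring C is opened at O1–C2 and C2–C3 (C2 from an amide acetal). The C3–C4 bond is then cut to a benzoate and (3,4-dimethoxyphenyl)acetic acid. Ring A is cut at C5–C6 and C7–C8 into a 2-pyrone and a ketene acetal.
- Enabling feature: ring A carries the carbonyl carbon on C4a, oxygen on C8a, C7 and C6, prenyl on C8 and hydrogen on C5. C4a, C8a, C8 and C5 map onto C5, C4, C3 and C6 of a 4-acyloxy-3-prenyl-2-pyrone-5-carboxylate. C6–OMe and C7–OH map onto the two carbons of the bis-silyl ketene acetal of methoxyacetic acid.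
- Forward: the pyrone is built from dimethyl 3-oxopentanedioate and prenylated at C3. Ring A then arises by (4+2) cycloaddition, CO2 loss and Me3SiOH loss. The ring B fragment is joined by a decarboxylative Claisen condensation, and ring C closes last.
- Stereochemistry: the target has no stereocentre and no stereogenic double bond; the sp3 centres of the cycloadduct are erased on aromatisation.

Key step: step 5

Remark: positions of the target are numbered as in chromen-4-one (O1, C2–C8a). The geometry or configuration of the transient compounds 2, 9, 10, 16 and 18 is left uncontrolled because each is erased within the same step.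

**Step 1**
Reactants: 1 dimethyl 3-oxopentanedioate
Product: 3 methyl 4-hydroxy-2-oxo-2H-pyran-5-carboxylate, via methoxymethylidene diester 2 (not isolated)
Conditions: HC(OMe)3 (1.1 equiv), Ac2O (2.2 equiv), 120 °C; evaporate; 2 M HCl aq, rt
Reagents that add atoms: trimethyl orthoformate, COC(OC)OC; water, O
Why: Alkoxymethylenation of an active methylene with an orthoformate in Ac2O is a standard condensation, and aqueous acid should hydrolyse the enol ether of 2 to the hydroxymethylene tautomer, whose enol oxygen lactonises onto the distal ester to close the 4-hydroxy-2-pyrone.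

**Step 2**
Reactants: 3 methyl 4-hydroxy-2-oxo-2H-pyran-5-carboxylate; 4 prenyl bromide (1-bromo-3-methylbut-2-ene)
Product: 5 methyl 4-hydroxy-3-(3-methylbut-2-enyl)-2-oxo-2H-pyran-5-carboxylate
Conditions: K2CO3 (1.1 equiv), Pd(PPh3)4 (5 mol %), DMF, rt → 50 °C
Reagents that add atoms: none
Why: Tsuji–Trost allylation, in which zerovalent palladium ionises prenyl bromide (and any O-prenyl ether formed in the background, a vinylogous allyl ester) to the 1,1-dimethylallyl complex, and the soft pyronate anion should attack its unsubstituted terminus through C3, the only nucleophilic carbon, so that the mixture settles on the C-linked linear prenyl isomer.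

**Step 3**
Reactants: 5 methyl 4-hydroxy-3-(3-methylbut-2-enyl)-2-oxo-2H-pyran-5-carboxylate
Product: 6 methyl 4-acetoxy-3-(3-methylbut-2-enyl)-2-oxo-2H-pyran-5-carboxylate
Conditions: Ac2O, pyridine, CH2Cl2, 0 °C → rt; non-aqueous work-up
Reagents that add atoms: acetic anhydride, CC(=O)OC(C)=O
Why: O-Acylation of the acidic 4-hydroxyl under standard anhydride/pyridine conditions; with C3 substituted the acetate cannot shift to carbon, and the enol ester both masks the future C8a oxygen and lowers the LUMO of the diene.

**Step 4**
Reactants: 7 methoxyacetic acid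
Product: 8 2-methoxy-1,1-bis(trimethylsilyloxy)ethene
Conditions: LiN(iPr)2 (2.2 equiv), THF, −78 → 0 °C; Me3SiCl (2.5 equiv), −78 °C → rt; filter, distil
Reagents that add atoms: chlorotrimethylsilane, C[Si](C)(C)Cl
Why: Double deprotonation of the acid to its enediolate and O,O-silylation is the standard preparation of ketene bis(trimethylsilyl) acetals from α-substituted acids, and the product has no E/Z isomers because both acetal substituents are the same.

**Step 5**
Reactants: 6 methyl 4-acetoxy-3-(3-methylbut-2-enyl)-2-oxo-2H-pyran-5-carboxylate; 8 2-methoxy-1,1-bis(trimethylsilyloxy)ethene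
Product: 12 methyl 2-acetoxy-4-hydroxy-5-methoxy-3-(3-methylbut-2-enyl)benzoate, via bridged lactone adduct 9 (not isolated), via cyclohexadiene 10 (not isolated), via aryl silyl ether 11 (not isolated)
Conditions: 8 (3 equiv), toluene, 110 °C, sealed tube; then 1 M HCl, THF, 0 °C
Reagents that add atoms: none
Why: The pyrone diene (C3=C4–C5=C6, made electron-poor by the C5 ester, the lactone carbonyl and the 4-acetoxy group) and the electron-rich ketene acetal should combine in an asynchronous inverse-electron-demand Diels–Alder reaction, the methoxy-bearing carbon bonding first to pyrone C6 and the acetal carbon then closing onto C3 to give bridged lactone 9. Retro-(4+2) loss of CO2 gives cyclohexadiene 10, whose only aromatising pathway is 1,2-elimination of Me3SiOH (the methoxy carbon has no saturated hydrogen-bearing neighbour), so silyl ether 11 results and is hydrolysed to 12 on work-up. The closest known reaction type is the benzannulation of 2-pyrone-5-carboxylates with ketene acetals and 1,1,2-trialkoxyethenes, which likewise ends with CO2 extrusion and loss of an alcohol. Ring A closes as a six-membered carbocycle by intermolecular (4+2) cycloaddition, four carbons coming from the pyrone and two from the ketene acetal, with both new bonds (C5–C6 and C7–C8 of the isoflavone) formed in this step. No stereocentre is set: the three sp3 centres of 9 form without control and vanish on aromatisation. The selectivity needed is regiochemical and is secured by polarity, since pyrone C6 is β to the ester and the vinylogous terminus of the lactone, while in 8 two silyloxy donors outweigh one methoxy and make the CH(OMe) carbon the nucleophilic end, which places OMe next to the ring C–H and the silyloxy carbon next to the prenyl-bearing carbon.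

**Step 6**
Reactants: 12 methyl 2-acetoxy-4-hydroxy-5-methoxy-3-(3-methylbut-2-enyl)benzoate
Product: 13 methyl 2,4-dihydroxy-5-methoxy-3-(3-methylbut-2-enyl)benzoate
Conditions: K2CO3 (0.2 equiv), MeOH, 0 °C → rt
Reagents that add atoms: none
Why: Base-catalysed methanolysis (transesterification) of a phenyl acetate is far faster than any change at the methyl benzoate, which in methanol can only exchange with itself.

**Step 7**
Reactants: 13 methyl 2,4-dihydroxy-5-methoxy-3-(3-methylbut-2-enyl)benzoate
Product: 14 methyl 5-methoxy-2,4-bis(methoxymethoxy)-3-(3-methylbut-2-enyl)benzoate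
Conditions: NaH (2.5 equiv), MeOCH2Cl (2.6 equiv), DMF, 0 °C → rt
Reagents that add atoms: chloromethyl methyl ether, COCCl
Why: Williamson-type O-alkylation of both phenoxides gives base-stable acetal protection, needed because free phenoxides would deactivate the ester in step 8; NaH in DMF is chosen because the C2 hydroxyl is hydrogen-bonded to the ester and flanked by the prenyl group.

**Step 8**
Reactants: 14 methyl 5-methoxy-2,4-bis(methoxymethoxy)-3-(3-methylbut-2-enyl)benzoate; 15 (3,4-dimethoxyphenyl)acetic acid
Product: 17 2-(3,4-dimethoxyphenyl)-1-[5-methoxy-2,4-bis(methoxymethoxy)-3-(3-methylbut-2-enyl)phenyl]ethanone, via keto acid 16 (not isolated)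
Conditions: 15 (1.3 equiv), NaN(SiMe3)2 (4 equiv), DMF, −10 °C → rt; then cold 1 M HCl to pH 4, 40 °C
Reagents that add atoms: none
Why: Crossed Claisen condensation of the arylacetic acid dianion with the non-enolisable methyl benzoate gives the β-keto carboxylate, shielded from further attack as its enolate, and acidification triggers the usual decarboxylation of the β-keto acid to the benzyl aryl ketone.

**Step 9**
Reactants: 17 2-(3,4-dimethoxyphenyl)-1-[5-methoxy-2,4-bis(methoxymethoxy)-3-(3-methylbut-2-enyl)phenyl]ethanone
Product: 19 3-(3,4-dimethoxyphenyl)-7-hydroxy-6-methoxy-8-(3-methylbut-2-enyl)chromen-4-one, via enaminone 18 (not isolated)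
Conditions: Me2NCH(OMe)2 (3 equiv), toluene, 100 °C; evaporate; 3 M HCl in MeOH, rt → 40 °C
Reagents that add atoms: N,N-dimethylformamide dimethyl acetal, COC(OC)N(C)C
Why: Condensation of the activated methylene with the amide acetal gives the enaminone, and methanolic HCl should cleave both methoxymethyl acetals so that the freed C8a hydroxyl adds to the enaminone β-carbon and expels dimethylamine (conjugate addition–elimination closing ring C), the standard deoxybenzoin route to isoflavones; the acid is kept mild so that the C7 hydroxyl does not add to the prenyl double bond.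

**Compound list**

1 | dimethyl 3-oxopentanedioate | COC(=O)CC(=O)CC(=O)OC | starting material
2 | dimethyl 2-(methoxymethylidene)-3-oxopentanedioate (E/Z not defined) | COC=C(C(=O)OC)C(=O)CC(=O)OC | intermediate (not isolated)
3 | methyl 4-hydroxy-2-oxo-2H-pyran-5-carboxylate | COC(=O)C1=COC(=O)C=C1O | intermediate
4 | prenyl bromide (1-bromo-3-methylbut-2-ene) | CC(C)=CCBr | starting material
5 | methyl 4-hydroxy-3-(3-methylbut-2-enyl)-2-oxo-2H-pyran-5-carboxylate | COC(=O)C1=COC(=O)C(CC=C(C)C)=C1O | intermediate
6 | methyl 4-acetoxy-3-(3-methylbut-2-enyl)-2-oxo-2H-pyran-5-carboxylate | COC(=O)C1=COC(=O)C(CC=C(C)C)=C1OC(C)=O | intermediate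
7 | methoxyacetic acid | COCC(=O)O | starting material
8 | 2-methoxy-1,1-bis(trimethylsilyloxy)ethene | COC=C(O[Si](C)(C)C)O[Si](C)(C)C | intermediate
9 | methyl 5-acetoxy-7-methoxy-4-(3-methylbut-2-enyl)-3-oxo-8,8-bis(trimethylsilyloxy)-2-oxabicyclo[2.2.2]oct-5-ene-6-carboxylate (mixture of stereoisomers) | CC(C)=CCC12C(=O)OC(C(C(=O)OC)=C1OC(C)=O)C(OC)C2(O[Si](C)(C)C)O[Si](C)(C)C | intermediate (not isolated)
10 | methyl 6-acetoxy-3-methoxy-5-(3-methylbut-2-enyl)-4,4-bis(trimethylsilyloxy)cyclohexa-1,5-diene-1-carboxylate (racemic) | COC(=O)C1=CC(OC)C(O[Si](C)(C)C)(O[Si](C)(C)C)C(CC=C(C)C)=C1OC(C)=O | intermediate (not isolated)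
11 | methyl 2-acetoxy-5-methoxy-3-(3-methylbut-2-enyl)-4-(trimethylsilyloxy)benzoate | COC(=O)c1cc(OC)c(O[Si](C)(C)C)c(CC=C(C)C)c1OC(C)=O | intermediate (not isolated)
12 | methyl 2-acetoxy-4-hydroxy-5-methoxy-3-(3-methylbut-2-enyl)benzoate | COC(=O)c1cc(OC)c(O)c(CC=C(C)C)c1OC(C)=O | intermediate
13 | methyl 2,4-dihydroxy-5-methoxy-3-(3-methylbut-2-enyl)benzoate | COC(=O)c1cc(OC)c(O)c(CC=C(C)C)c1O | intermediate
14 | methyl 5-methoxy-2,4-bis(methoxymethoxy)-3-(3-methylbut-2-enyl)benzoate | COCOc1c(CC=C(C)C)c(OCOC)c(OC)cc1C(=O)OC | intermediate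
15 | (3,4-dimethoxyphenyl)acetic acid | COc1ccc(CC(=O)O)cc1OC | starting material
16 | 2-(3,4-dimethoxyphenyl)-3-[5-methoxy-2,4-bis(methoxymethoxy)-3-(3-methylbut-2-enyl)phenyl]-3-oxopropanoic acid (racemic) | COCOc1c(CC=C(C)C)c(OCOC)c(OC)cc1C(=O)C(C(=O)O)c1ccc(OC)c(OC)c1 | intermediate (not isolated)
17 | 2-(3,4-dimethoxyphenyl)-1-[5-methoxy-2,4-bis(methoxymethoxy)-3-(3-methylbut-2-enyl)phenyl]ethanone | COCOc1c(CC=C(C)C)c(OCOC)c(OC)cc1C(=O)Cc1ccc(OC)c(OC)c1 | intermediate
18 | 3-(dimethylamino)-2-(3,4-dimethoxyphenyl)-1-[5-methoxy-2,4-bis(methoxymethoxy)-3-(3-methylbut-2-enyl)phenyl]prop-2-en-1-one (E/Z not defined) | COCOc1c(CC=C(C)C)c(OCOC)c(OC)cc1C(=O)C(=CN(C)C)c1ccc(OC)c(OC)c1 | intermediate (not isolated)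
19 | 3-(3,4-dimethoxyphenyl)-7-hydroxy-6-methoxy-8-(3-methylbut-2-enyl)chromen-4-one | COc1ccc(-c2coc3c(CC=C(C)C)c(O)c(OC)cc3c2=O)cc1OC | target

**Step count and risks**

Total steps: 9. Longest linear sequence: 8 (steps 1, 2, 3, 5, 6, 7, 8, 9 from compound 1); step 4 is a one-step side branch.

Steps most likely to fail:

1. Step 5. The second bond of the cycloaddition has to form at the fully substituted, prenyl-bearing C3 of the pyrone. Conversion may therefore be slow, or the reaction may divert to acetyl transfer from the enol ester to the ketene acetal or to conjugate addition without ring closure. The fallback brings in the prenyl group after the benzannulation and sets out from 3. Acetylation (Ac2O, pyridine) would give methyl 4-acetoxy-2-oxo-2H-pyran-5-carboxylate F1, whose unsubstituted C3 should accept 8 more readily. The same thermal sequence would pass through methyl 5-acetoxy-7-methoxy-3-oxo-8,8-bis(trimethylsilyloxy)-2-oxabicyclo[2.2.2]oct-5-ene-6-carboxylate F2, then methyl 6-acetoxy-3-methoxy-4,4-bis(trimethylsilyloxy)cyclohexa-1,5-diene-1-carboxylate F3, then methyl 2-acetoxy-5-methoxy-4-(trimethylsilyloxy)benzoate F4. Acid work-up would give methyl 2-acetoxy-4-hydroxy-5-methoxybenzoate F5. Etherification of its free hydroxyl with methyl 2-methylbut-3-en-2-yl carbonate under Pd(PPh3)4 catalysis (THF, 0 °C) would give methyl 2-acetoxy-5-methoxy-4-(2-methylbut-3-en-2-yloxy)benzoate F6. Aromatic Claisen rearrangement (N,N-diethylaniline, 180 °C) into the only free ortho position would then rejoin the route at 12.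

2. Step 2. Alkylation may go to oxygen, to the tertiary allyl terminus or twice at C3 if the palladium-mediated equilibration is slower than the background reaction. The fallback fixes the prenyl group on carbon before the pyrone exists and sets out from 1. Mono-C-alkylation with 4 (NaH, THF, 0 °C) would give dimethyl 2-(3-methylbut-2-enyl)-3-oxopentanedioate F7. Methoxymethylenation of the remaining CH2 (HC(OMe)3, Ac2O, 120 °C) would give dimethyl 2-(methoxymethylidene)-4-(3-methylbut-2-enyl)-3-oxopentanedioate F8. Brief treatment with dilute aqueous HCl at rt would close the lactone and rejoin the route at 5.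

3. Step 8. The electron-rich, ortho-substituted ester may be acylated too slowly, so that the dianion is consumed by side reactions and the ester is recovered. The fallback replaces the condensation by an organometallic addition and sets out from 14. Treatment with MeNH(OMe)·HCl and i-PrMgCl (THF, −20 °C) would give N,5-dimethoxy-N-methyl-2,4-bis(methoxymethoxy)-3-(3-methylbut-2-enyl)benzamide F9. Addition of 3,4-(MeO)2C6H3CH2MgCl (from 3,4-dimethoxybenzyl chloride and Mg, THF, 0 °C) would stop at the ketone stage and rejoin the route at 17.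

**Further compounds**

F1 | step 5 | methyl 4-acetoxy-2-oxo-2H-pyran-5-carboxylate | COC(=O)C1=COC(=O)C=C1OC(C)=O
F2 | step 5 | methyl 5-acetoxy-7-methoxy-3-oxo-8,8-bis(trimethylsilyloxy)-2-oxabicyclo[2.2.2]oct-5-ene-6-carboxylate (mixture of stereoisomers) | O=C1OC2C(C(=O)OC)=C(OC(C)=O)C1C(O[Si](C)(C)C)(O[Si](C)(C)C)C2OC
F3 | step 5 | methyl 6-acetoxy-3-methoxy-4,4-bis(trimethylsilyloxy)cyclohexa-1,5-diene-1-carboxylate (racemic) | COC(=O)C1=CC(OC)C(O[Si](C)(C)C)(O[Si](C)(C)C)C=C1OC(C)=O
F4 | step 5 | methyl 2-acetoxy-5-methoxy-4-(trimethylsilyloxy)benzoate | COC(=O)c1cc(OC)c(O[Si](C)(C)C)cc1OC(C)=O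
F5 | step 5 | methyl 2-acetoxy-4-hydroxy-5-methoxybenzoate | COC(=O)c1cc(OC)c(O)cc1OC(C)=O
F6 | step 5 | methyl 2-acetoxy-5-methoxy-4-(2-methylbut-3-en-2-yloxy)benzoate | COC(=O)c1cc(OC)c(OC(C)(C)C=C)cc1OC(C)=O
F7 | step 2 | dimethyl 2-(3-methylbut-2-enyl)-3-oxopentanedioate (racemic) | COC(=O)CC(=O)C(CC=C(C)C)C(=O)OC
F8 | step 2 | dimethyl 2-(methoxymethylidene)-4-(3-methylbut-2-enyl)-3-oxopentanedioate (E/Z not defined, racemic) | COC=C(C(=O)OC)C(=O)C(CC=C(C)C)C(=O)OC
F9 | step 8 | N,5-dimethoxy-N-methyl-2,4-bis(methoxymethoxy)-3-(3-methylbut-2-enyl)benzamide | COCOc1c(CC=C(C)C)c(OCOC)c(OC)cc1C(=O)N(C)OC
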